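| setting | ash | elm | flask |
|---|---|---|---|
| L | 13 mM | 30 mM | 20 mM |
| remark | run made earlier | run made earlier |  |
| time |  |  | 80 min |

| run | time / min | E / % | D / % |
|---|---|---|---|
| ash | 8.00 | 40.1 | 13.1 |
| ash | 20.0 | 69.0 | 11.4 |
| ash | 40.0 | 82.8 | 6.4 |
| ash | 60.0 | 84.1 | 3.0 |
| ash | 80.0 | 81.3 | 2.3 |
| elm | 6.00 | 31.3 | 21.3 |
| elm | 12.0 | 49.3 | 25.2 |
| elm | 25.0 | 70.9 | 19.9 |
| elm | 40.0 | 78.2 | 13.3 |
| elm | 80.0 | 77.4 | 8.0 |

(readings scatter by 0.5 percentage points)

- a species is counted by the L in it: one D counts as two
- amounts and yields of E count D too
- steps that have been proposed: L <-> E + J; L + E <-> D; E -> G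
- in an amount of E, one D counts as one E

**Two times.** In the small charge, the ash run, E as counted (free E plus one per D) reached 40.1% at 8.00 min. Taken as first-order, that gave me 10.8 min as the conversion time, the half-life of unconverted L, with the L bound in D counted as unconverted. From 60.0 min to 80.0 min the same run fell from 84.1% to 81.3%, which gave 409 min as the loss time, the half-life of counted E on its way to G. This is a rough reading: the fall was 2.8 percentage points, against a scatter of 0.5 points on each reading.

**My reckoning.** The asked 80 min is longer than the conversion time and shorter than the loss time, so I expected E near its plateau. Interpolating between the two charges gave E 79.7% and D 4.65%. Loss running after the conversion time gave G 11.1%. One J per L converted gave 18.1 mM of J.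

1. how much E the flask holds at 80 min, in percent of the L charged
2. how much D the flask holds at 80 min, in percent of the L charged
3. how much G the flask holds at 80 min, in percent of the L charged
4. concentration of J at 80 min, in mM

**The result.** The forecast said E 79.6%, D 4.4%, J 19.3 mM and G 16.8%, a G above mine, taken from a balance of the earlier runs, “with about 1% L left”. The flask gave E 80.0%, D 4.47%, G 13.0% and J 18.6 mM.

    L ⇌ E + J (K = 0.370 M, k = 4.20 /h)
    L + E ⇌ D, settled at all times (K = 30.0 /M)
    E → G (k = 0.150 /h)

**What stands.** In this flask the half-life of L by the forward rate of the first step alone was 9.9 min, while free E had a half-life of 4.6 h by conversion into G alone, long against 80 min. Net turnover up to 80 min was 93.0% of the charge through the first step and 13.0% on to G. The asked time was 0.196 of my loss time. Carried on to 5.0 h, that loss time put the flask's E, D counted, at 55.1%, and the flask left that long holds 49.3%.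

The earlier runs and the new flask were generated by integration for substances that don't exist, and the scatter is random.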